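## Retrosynthetic overview

1. Target 25 ⇒ hypotaurine 21 + dienol lactone quinone 20; the thiazine 1,1-dioxide ring is formed last by sulfinate/amine addition and oxidation.
2. 20 ⇒ dienone quinone 19 by Baeyer–Villiger oxygen insertion (ring B, six- to seven-membered); 19 ⇒ enone 18 ⇒ bromo naphthoquinone ketone 14 (Stille acetylation, aldol closure of ring B).
3. Rings C and D of 14 ⇒ p-benzoquinone 11 + thiophene 1,1-dioxide 10; the thiophene serves first as the cation-stabilising aryl group and then as a latent butadiene.
4. Quaternary stereocentre and ring A ⇒ enantioselective protio-semipinacol ring expansion (five- to six-membered) of vinyl cyclopentanol 5.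
5. 5 ⇒ 3,4-dibromothiophene 1 + 1-ethynylcyclopentan-1-ol 2. Ring order: A, then C and D together, then B (carbocycle, then lactone), then the thiazine.

Convention: tetracycles use tetraphene (benz[a]anthracene) locants: C12b quaternary carbon, C4 methyl-bearing ring A carbon, C6 ring B carbonyl, C8 and C11 quinone carbonyls. The lactones are described as 5-oxa-B-homo analogues (oxygen between C6 and C5).

Assumption: the target stereocentre is (S) as read from the SMILES. The same spatial arrangement is (S) in 6 to 17, (R) in 18 and 19, and (S) again from 20 on; the changes are CIP priority changes only.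

Assumption: the sense of induction of the new catalyst system in step 2 is assigned by experiment, and the catalyst antipode that gives (S)-6 is used.

Assumption: the methyl-bearing CH centre made in step 3 is carried as an epimer mixture, because it becomes sp2 in step 7.

## Route

Step 1
Reactants: 1 3,4-dibromothiophene; 2 1-ethynylcyclopentan-1-ol
Product: 5 1-[1-(4-bromothiophen-3-yl)ethenyl]cyclopentan-1-ol, via thienyl Grignard 3 (not isolated), via alkenylmagnesium alkoxide 4 (not isolated)
Conditions: 1 (2.5 equiv), i-PrMgCl·LiCl (2.5 equiv), THF, 0 → 25 °C; then 2 (1.0 equiv), CuI (10 mol%), THF/PhMe, 25 → 45 °C; aq NH4Cl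
Reagents that add atoms: none
Why: Br/Mg exchange desymmetrises 1 (a 3-thienyl Grignard next to Br does not eliminate), and CuI-catalysed anti-carbomagnesiation of the propargylic alkoxide (Duboudin–Jousseaume type) delivers the thienyl group to the internal alkyne carbon through the five-membered chelate 4, so protonation gives the 2-aryl allylic alcohol; no stereocentre is formed.

Step 2
Reactants: 5 1-[1-(4-bromothiophen-3-yl)ethenyl]cyclopentan-1-ol
Product: 6 (2S)-2-(4-bromothiophen-3-yl)-2-methylcyclohexan-1-one
Conditions: HCl (1.0 equiv, Et2O solution), chiral arylpyrrolidino-squaramide hydrogen-bond donor (10 mol%), PhMe, 4 Å MS, −40 → −20 °C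
Reagents that add atoms: none
Why: Proposed new method: HCl/chiral squaramide co-catalysed enantioselective protio-semipinacol ring expansion of a vinyl cyclopentanol, in which Markovnikov protonation of the 1,1-disubstituted alkene gives a thienyl-stabilised tertiary cation held as a contact ion pair by the squaramide-bound chloride and a ring CH2 then shifts to one face of the planar cation as the carbinol becomes C=O, which forms ring A and sets the quaternary stereocentre as (S); the closest known reactions are the HCl/squaramide protio-semipinacol expansion of vinyl cyclopropanols to cyclobutanones and Brønsted-acid-catalysed asymmetric Wagner–Meerwein shifts, and the step is new because a cyclopentanol offers little strain release and the cation carries a 4-bromo-3-thienyl group.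

Step 3
Reactants: 6 (2S)-2-(4-bromothiophen-3-yl)-2-methylcyclohexan-1-one
Product: 8 (2S,6RS)-2-(4-bromothiophen-3-yl)-2,6-dimethylcyclohexan-1-one, via lithium enolate 7 (not isolated)
Conditions: LiN(i-Pr)2 (1.1 equiv), THF, −78 °C; MeI (1.5 equiv), −78 → −20 °C
Reagents that add atoms: iodomethane IC
Why: Only C6 can enolise because C2 is quaternary, so a single enolate 7 forms and its SN2 methylation (enolate alkylation) installs the future C4 methyl group; C2 is untouched.

Step 4
Reactants: 8 (2S,6RS)-2-(4-bromothiophen-3-yl)-2,6-dimethylcyclohexan-1-one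
Product: 10 3-bromo-4-[(1S,3RS)-1,3-dimethyl-2-oxocyclohexyl]thiophene 1,1-dioxide, via thiophene S-oxide 9 (not isolated)
Conditions: dimethyldioxirane (3 equiv, acetone solution), CH2Cl2, 0 → 25 °C
Reagents that add atoms: dimethyldioxirane CC1(C)OO1
Why: Dimethyldioxirane transfers oxygen twice to sulfur (via 9) without touching the ketone or the C–Br bond and with no alkene present, a known dioxirane oxidation of thiophenes to 1,1-dioxides; the bulky 4-substituent slows dimerisation of the diene and the stereocentre is remote.

Step 5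
Reactants: 10 3-bromo-4-[(1S,3RS)-1,3-dimethyl-2-oxocyclohexyl]thiophene 1,1-dioxide; 11 p-benzoquinone
Product: 14 6-bromo-7-[(1S,3RS)-1,3-dimethyl-2-oxocyclohexyl]naphthalene-1,4-dione, via sulfone-bridged cycloadduct 12 (not isolated), via naphthalenediol 13 (not isolated)
Conditions: 11 (3 equiv), AcOH, 110 °C
Reagents that add atoms: none
Why: The thiophene 1,1-dioxide acts as a 2,3-disubstituted butadiene: Diels–Alder addition to benzoquinone gives 12, cheletropic loss of SO2 and enolisation give 13, and excess benzoquinone oxidises 13 to the 6,7-disubstituted naphthoquinone (an annulation known for 3,4-dihalothiophene dioxides), so rings C and D form in one operation without touching the stereocentre.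

Step 6
Reactants: 14 6-bromo-7-[(1S,3RS)-1,3-dimethyl-2-oxocyclohexyl]naphthalene-1,4-dione
Product: 18 (12bR,4RS)-4,12b-dimethyl-1,2,3,4-tetrahydrotetraphene-6,8,11(12bH)-trione, via enol ether 15 (not isolated), via diketone 16 (not isolated), via aldol 17 (not isolated)
Conditions: tributyl(1-ethoxyethenyl)stannane (1.3 equiv), Pd2(dba)3 (2.5 mol%), AsPh3 (10 mol%), CuI (10 mol%), 1,4-dioxane, 90 °C; then 2 M HCl, THF, 25 °C; then TsOH·H2O (0.3 equiv), PhMe, 100 °C, Dean–Stark
Reagents that add atoms: tributyl(1-ethoxyethenyl)stannane CCCC[Sn](CCCC)(CCCC)C(=C)OCC; water O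
Why: Stille coupling at the quinone-activated C–Br bond gives 15, acid hydrolysis gives methyl ketone 16, and TsOH-catalysed intramolecular aldol condensation (enol of the aryl methyl ketone onto the neighbouring ring ketone, then dehydration of 17) closes ring B under non-basic conditions that the quinone tolerates; C12b cannot enolise and keeps its configuration.

Step 7
Reactants: 18 (12bR,4RS)-4,12b-dimethyl-1,2,3,4-tetrahydrotetraphene-6,8,11(12bH)-trione
Product: 19 (12bR)-4,12b-dimethyl-1,2-dihydrotetraphene-6,8,11(12bH)-trione
Conditions: DDQ (1.2 equiv), TsOH·H2O (10 mol%), 1,4-dioxane, 100 °C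
Reagents that add atoms: none
Why: Acid-promoted dienolisation towards C4 and hydride abstraction from C3 by DDQ (the enone to linear dienone dehydrogenation known from 4-en-3-one steroids) introduce the C3=C4 alkene; the other α-carbon is aromatic and ring A cannot aromatise past quaternary C12b, so no other dehydrogenation is open.

Step 8
Reactants: 19 (12bR)-4,12b-dimethyl-1,2-dihydrotetraphene-6,8,11(12bH)-trione
Product: 20 (S)-dienol lactone quinone (5-oxa-B-homo analogue of 19)
Conditions: Me3SiOOSiMe3 (2 equiv), TMSOTf (20 mol%), 4 Å MS, CH2Cl2, −40 → 0 °C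
Reagents that add atoms: bis(trimethylsilyl) peroxide C[Si](C)(C)OO[Si](C)(C)C
Why: Baeyer–Villiger ring expansion under non-epoxidising Lewis acid/silyl peroxide conditions: the peroxide adds to the most Lewis-basic carbonyl (C6, activated by TMSOTf) and the dienyl carbon C5 migrates to oxygen in preference to the electron-poor quinonoid aryl carbon, which turns the six-membered enone into the seven-membered dienol lactone without touching the C3=C4 alkene, the quinone or the stereocentre.

Step 9
Reactants: 20 (S)-dienol lactone quinone; 21 hypotaurine (2-aminoethanesulfinic acid)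
Product: 25 CNP0348176.1 (target), via sulfonyl hydroquinone 22 (not isolated), via sulfonylquinone 23 (not isolated), via thiazine hydroquinone 24 (not isolated)
Conditions: 21 (1.5 equiv), Co(salen) [Co(C16H14N2O2), divalent cobalt] (5 mol%), air, MeCN/EtOH/H2O (1:1:1), 25 °C
Reagents that add atoms: none
Why: Known hypotaurine–quinone annulation: the sulfinate adds in Michael fashion at C9, beta to the C11 carbonyl, which is the more electron-poor one because C11a is para to the lactone carbonyl carbon and meta to the alkyl group, giving 22; aerobic oxidation gives 23, the amine closes the six-membered ring at C10 to give 24, and a second oxidation gives the target with SO2 at C9 and NH at C10, the stereocentre being untouched.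

## Compound list

1 | 3,4-dibromothiophene | Brc1cscc1Br | starting material
2 | 1-ethynylcyclopentan-1-ol | C#CC1(O)CCCC1 | starting material
3 | (4-bromothiophen-3-yl)magnesium chloride [not isolated] | Cl[Mg]c1cscc1Br | intermediate
4 | cyclic alkenylmagnesium alkoxide from carbomagnesiation (1-oxa-2-magnesacyclopent-3-ene, spiro-fused to cyclopentane, 4-bromothiophen-3-yl on the alkene carbon next to the spiro centre) [not isolated] | Brc1cscc1C1=C[Mg]OC12CCCC2 | intermediate
5 | 1-[1-(4-bromothiophen-3-yl)ethenyl]cyclopentan-1-ol | C=C(c1cscc1Br)C1(O)CCCC1 | intermediate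
6 | (2S)-2-(4-bromothiophen-3-yl)-2-methylcyclohexan-1-one | C[C@]1(CCCCC1=O)c1cscc1Br | intermediate
7 | lithium enolate of 6 (enolised towards C6) [not isolated] | C[C@]1(CCCC=C1O[Li])c1cscc1Br | intermediate
8 | (2S,6RS)-2-(4-bromothiophen-3-yl)-2,6-dimethylcyclohexan-1-one (C6 epimers) | C[C@]1(CCCC(C)C1=O)c1cscc1Br | intermediate
9 | 3-bromo-4-[(1S,3RS)-1,3-dimethyl-2-oxocyclohexyl]thiophene 1-oxide (sulfur configuration undefined) [not isolated] | C[C@]1(CCCC(C)C1=O)C1=CS(=O)C=C1Br | intermediate
10 | 3-bromo-4-[(1S,3RS)-1,3-dimethyl-2-oxocyclohexyl]thiophene 1,1-dioxide | C[C@]1(CCCC(C)C1=O)C1=CS(=O)(=O)C=C1Br | intermediate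
11 | p-benzoquinone | O=C1C=CC(=O)C=C1 | starting material
12 | SO2-bridged [4+2] adduct of 10 and 11 (7-thiabicyclo[2.2.1]heptene 7,7-dioxide fused to cyclohexenedione; endo/exo mixture, both converge) [not isolated] | O=C1C=CC(=O)C2C1C1C([C@]3(C)CCCC(C)C3=O)=C(Br)C2S1(=O)=O | intermediate
13 | 6-bromo-7-[(1S,3RS)-1,3-dimethyl-2-oxocyclohexyl]naphthalene-1,4-diol [not isolated] | Oc1ccc(O)c2cc(Br)c(cc12)[C@]1(C)CCCC(C)C1=O | intermediate
14 | 6-bromo-7-[(1S,3RS)-1,3-dimethyl-2-oxocyclohexyl]naphthalene-1,4-dione | O=C1C=CC(=O)c2cc(Br)c(cc12)[C@]1(C)CCCC(C)C1=O | intermediate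
15 | 6-(1-ethoxyethenyl)-7-[(1S,3RS)-1,3-dimethyl-2-oxocyclohexyl]naphthalene-1,4-dione [not isolated] | CCOC(=C)c1cc2C(=O)C=CC(=O)c2cc1[C@]1(C)CCCC(C)C1=O | intermediate
16 | 6-acetyl-7-[(1S,3RS)-1,3-dimethyl-2-oxocyclohexyl]naphthalene-1,4-dione [not isolated] | CC(=O)c1cc2C(=O)C=CC(=O)c2cc1[C@]1(C)CCCC(C)C1=O | intermediate
17 | (12bS)-4a-hydroxy-4,12b-dimethyl-1,2,3,4,4a,5-hexahydrotetraphene-6,8,11(12bH)-trione (mixture at C4 and C4a) [not isolated] | CC1CCC[C@]2(C)C1(O)CC(=O)c1cc3c(cc12)C(=O)C=CC3=O | intermediate
18 | (12bR,4RS)-4,12b-dimethyl-1,2,3,4-tetrahydrotetraphene-6,8,11(12bH)-trione (C4 epimers) | CC1CCC[C@]2(C)C1=CC(=O)c1cc3c(cc12)C(=O)C=CC3=O | intermediate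
19 | (12bR)-4,12b-dimethyl-1,2-dihydrotetraphene-6,8,11(12bH)-trione | CC1=CCC[C@]2(C)C1=CC(=O)c1cc3c(cc12)C(=O)C=CC3=O | intermediate
20 | (S)-dienol lactone quinone: 5-oxa-B-homo analogue of 19, ring B = C6a–C(=O)–O–CH=C4a–C12b(CH3)–C12a (seven-membered), C3=C4 alkene and 1,4-naphthoquinone retained | CC1=CCC[C@]2(C)C1=COC(=O)c1cc3c(cc12)C(=O)C=CC3=O | intermediate
21 | hypotaurine (2-aminoethanesulfinic acid) | NCCS(=O)O | starting material
22 | (S)-sulfonyl hydroquinone: 20 reduced to the 8,11-diol with a 2-aminoethylsulfonyl group at C9 [not isolated] | CC1=CCC[C@]2(C)C1=COC(=O)c1cc3c(cc12)c(O)cc(c3O)S(=O)(=O)CCN | intermediate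
23 | (S)-sulfonylquinone: 20 with a 2-aminoethylsulfonyl group at C9 [not isolated] | CC1=CCC[C@]2(C)C1=COC(=O)c1cc3c(cc12)C(=O)C=C(C3=O)S(=O)(=O)CCN | intermediate
24 | (S)-thiazine-fused hydroquinone (leuco form of 25; 8,11-diol, NH at C10, SO2 at C9) [not isolated] | CC1=CCC[C@]2(C)C1=COC(=O)c1cc3c(cc12)c(O)c1NCCS(=O)(=O)c1c3O | intermediate
25 | CNP0348176.1: 20 with a 3,4-dihydro-2H-1,4-thiazine 1,1-dioxide fused to the quinone C9=C10 bond, SO2 at C9 (next to C8=O), NH at C10 (next to C11=O), (S) at the quaternary carbon | CC1=CCC[C@]2(C)C1=COC(=O)c1cc3c(cc12)C(=O)C1=C(C3=O)S(=O)(=O)CCN1 | target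

## Step count and risks

Total step count: 9. Longest linear sequence: 9 steps (from 3,4-dibromothiophene 1).

**Step 2 (proposed new ring expansion).** The cyclopentanol gives little strain release, so ionisation of the tertiary alcohol, elimination or chloride capture may compete, and the enantioselectivity is untested. The fallback uses known chemistry, sets out from 1 and comes back at 6. Grignard 3 is made from 1 as in step 1 and added to 2-chlorocyclohexanone (THF, −20 °C) to give the chloromagnesium alkoxide of 1-(4-bromothiophen-3-yl)-2-chlorocyclohexan-1-ol F1. On switching to toluene and heating to 100 °C this undergoes the classical 1,2-aryl shift with loss of chloride to give racemic 2-(4-bromothiophen-3-yl)cyclohexan-1-one F2. Asymmetric phase-transfer methylation of the aryl-stabilised enolate (MeI, CsOH·H2O, PhMe, −20 °C, chiral N-spiro binaphthyl quaternary ammonium bromide), a known method for 2-arylcyclohexanones, then gives 6.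

**Step 8 (Baeyer–Villiger on a conjugated dienone).** The ketone may be too unreactive, the aryl group may migrate, or the C3=C4 alkene or the product dienol ester may be oxidised. The fallback moves the oxygen insertion ahead of the dehydrogenation; it sets out from 18 and comes back at 20. Enone 18, whose only alkenes are electron-poor, is treated with CF3CO3H (from urea·H2O2 and (CF3CO)2O, Na2HPO4, CH2Cl2, 0 °C, 1.05 equiv) in the known vinyl-migration Baeyer–Villiger of cyclic enones, giving the (S)-enol lactone quinone lacking the C3=C4 alkene F3. Wohl–Ziegler bromination at the tertiary allylic C4 (NBS, AIBN, PhCF3, 80 °C) gives the (S)-C4 bromide F4, and dehydrobromination (LiBr, Li2CO3, DMF, 100 °C) gives 20.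

**Step 9 (regiochemistry of the thiazine annulation).** With free hypotaurine an amine-first pathway can compete with sulfinate-first addition and give the isomer with N and S exchanged. The fallback enforces sulfinate-first addition by masking the nitrogen; it sets out from 20 and 21 and comes back at 23. Hypotaurine 21 is converted with Boc2O/NaHCO3 into 2-[(tert-butoxycarbonyl)amino]ethane-1-sulfinic acid F5 (used as its sodium salt). Conjugate addition of F5 to 20 (AcOH/EtOH, 25 °C) gives the (S)-C9 sulfonyl hydroquinone carbamate F6, and Ag2O oxidation gives the (S)-C9 sulfonylquinone carbamate F7. TFA then removes the Boc group to release 23, which on neutralisation (NaHCO3) in air cyclises and oxidises through 24 to 25.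

Further compounds
F1 | step 2 | 1-(4-bromothiophen-3-yl)-2-chlorocyclohexan-1-ol (racemic, formed as its chloromagnesium alkoxide) | OC1(CCCCC1Cl)c1cscc1Br
F2 | step 2 | 2-(4-bromothiophen-3-yl)cyclohexan-1-one (racemic) | O=C1CCCCC1c1cscc1Br
F3 | step 8 | (S)-enol lactone quinone lacking the C3=C4 alkene (5-oxa-B-homo analogue of 18, C4 epimers) | CC1CCC[C@]2(C)C1=COC(=O)c1cc3c(cc12)C(=O)C=CC3=O
F4 | step 8 | (S)-C4 tertiary allylic bromide of F3 (C4 configuration undefined) | CC1(Br)CCC[C@]2(C)C1=COC(=O)c1cc3c(cc12)C(=O)C=CC3=O
F5 | step 9 | 2-[(tert-butoxycarbonyl)amino]ethane-1-sulfinic acid | CC(C)(C)OC(=O)NCCS(=O)O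
F6 | step 9 | (S)-C9 sulfonyl hydroquinone carbamate (8,11-diol of 20 with a 2-(Boc-amino)ethylsulfonyl group at C9) | CC1=CCC[C@]2(C)C1=COC(=O)c1cc3c(cc12)c(O)cc(c3O)S(=O)(=O)CCNC(=O)OC(C)(C)C
F7 | step 9 | (S)-C9 sulfonylquinone carbamate (20 with a 2-(Boc-amino)ethylsulfonyl group at C9) | CC1=CCC[C@]2(C)C1=COC(=O)c1cc3c(cc12)C(=O)C=C(C3=O)S(=O)(=O)CCNC(=O)OC(C)(C)C
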